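**Strategy**

Ring C is disconnected at C3–C4 and O1–C2: its C2–C3–C4 unit is a latent 1,3-dicarbonyl, carried as a 3,5-diarylisoxazole. The key step, a [3+2] cycloaddition of a ring A nitrile oxide (its carbon becomes C4) to a ring B arylacetylene, joins both arenes and makes C3–C4 and a temporary O–C2 bond in one operation. It exploits C4a lying between the oxygenated C5 and C8a, so the di-ortho-substituted nitrile oxide does not dimerise and can be made beforehand. The precursor is a hexasubstituted benzonitrile oxide with benzyl on the C8a oxygen, MOM on the C6 oxygen and three methoxy groups; hydrogenolysis, then acid, unmask and close the pyranone.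

Key step: step 11

Remark 1: after N–O cleavage of the isoxazole the nitrogen remains on C4 and the former ring oxygen is the C2 ketone. Ring C therefore closes by condensation of the C8a hydroxyl with the C2 carbonyl (loss of water), and the C4 oxygen comes from water with loss of ammonia.
Remark 2: the C6 oxygen is carried as a MOM ether, not a benzyl ether, so that hydrogenolysis frees only the C8a phenol and no air-sensitive trimethoxyhydroquinone is handled. The ring B oxygen stays as its MOM ether until ring C is closed, so that it cannot compete in the ring closure.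
Remark 3: oxime 9 is drawn as the E isomer; its geometry is lost in step 8.

**Route**

Step 1
Reactants: 1 syringaldehyde (4-hydroxy-3,5-dimethoxybenzaldehyde)
Product: 2 3,5-dimethoxy-4-(methoxymethoxy)benzaldehyde
Conditions: MOMCl, iPr2NEt, CH2Cl2, 0 °C to rt
Reagents that add atoms: chloromethyl methyl ether (MOMCl), COCCl
Why: O-alkylation of the acidic phenol by the reactive α-chloro ether under amine base is a standard MOM protection, and the acetal is chosen because it tolerates NBS, hot methoxide, peracid and hydrogenolysis and leaves only in the last step.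

Step 2
Reactants: 2 3,5-dimethoxy-4-(methoxymethoxy)benzaldehyde
Product: 3 2-bromo-3,5-dimethoxy-4-(methoxymethoxy)benzaldehyde
Conditions: NBS, MeCN, rt
Reagents that add atoms: N-bromosuccinimide, O=C1CCC(=O)N1Br
Why: Electrophilic aromatic bromination with NBS takes place at one of the two equivalent ring positions, each activated by an ortho and a para alkoxy group as in 3,4,5-trialkoxybenzaldehydes, and it liberates no HBr that could attack the acetal.

Step 3
Reactants: 3 2-bromo-3,5-dimethoxy-4-(methoxymethoxy)benzaldehyde
Product: 4 2,3,5-trimethoxy-4-(methoxymethoxy)benzaldehyde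
Conditions: NaOMe, CuBr (10 mol%), EtOAc (cat.), MeOH–DMF, 100 °C
Reagents that add atoms: sodium methoxide, [Na+].[O-]C
Why: Ullmann-type copper-catalysed methoxylation of the aryl bromide, assisted by the ortho formyl group and the ester co-catalyst, replaces Br by OMe while the aldehyde is masked reversibly as its hemiacetal alkoxide and returns on work-up.

Step 4
Reactants: 4 2,3,5-trimethoxy-4-(methoxymethoxy)benzaldehyde
Product: 6 2,3,5-trimethoxy-4-(methoxymethoxy)phenol, via aryl formate 5 (not isolated)
Conditions: mCPBA, CH2Cl2, 0 °C to rt; aq. NaHCO3 wash; then K2CO3 (cat.), MeOH, rt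
Reagents that add atoms: 3-chloroperbenzoic acid (mCPBA), OOC(=O)c1cccc(Cl)c1
Why: Baeyer–Villiger (Dakin-type) oxidation of an electron-rich benzaldehyde proceeds by aryl migration, favoured here by ortho and para alkoxy groups, and methanolysis of the formate ester releases the phenol.

Step 5
Reactants: 6 2,3,5-trimethoxy-4-(methoxymethoxy)phenol
Product: 7 2-hydroxy-3,4,6-trimethoxy-5-(methoxymethoxy)benzaldehyde
Conditions: MgCl2, Et3N, (CH2O)n, MeCN, 80 °C
Reagents that add atoms: paraformaldehyde (as formaldehyde), C=O
Why: Casnati–Skattebøl ortho-formylation: the magnesium phenoxide delivers formaldehyde to the only unsubstituted ring carbon, which is ortho to the hydroxyl, and Oppenauer-type hydride transfer to a second formaldehyde gives the salicylaldehyde under basic conditions that spare the MOM ether.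

Step 6
Reactants: 7 2-hydroxy-3,4,6-trimethoxy-5-(methoxymethoxy)benzaldehyde
Product: 8 2-(benzyloxy)-3,4,6-trimethoxy-5-(methoxymethoxy)benzaldehyde
Conditions: BnBr, K2CO3, DMF, 60 °C
Reagents that add atoms: benzyl bromide, BrCc1ccccc1
Why: Williamson etherification of the chelated phenol in a dipolar aprotic solvent, with benzyl chosen because it leaves in the same hydrogenation that opens the isoxazole.

Step 7
Reactants: 8 2-(benzyloxy)-3,4,6-trimethoxy-5-(methoxymethoxy)benzaldehyde
Product: 9 (E)-2-(benzyloxy)-3,4,6-trimethoxy-5-(methoxymethoxy)benzaldehyde oxime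
Conditions: NH2OH·HCl, NaOAc, EtOH–H2O, rt
Reagents that add atoms: hydroxylamine hydrochloride, NO.Cl
Why: Condensation of the aldehyde with hydroxylamine in acetate buffer gives the aldoxime without touching the acid-labile acetal.

Step 8
Reactants: 9 (E)-2-(benzyloxy)-3,4,6-trimethoxy-5-(methoxymethoxy)benzaldehyde oxime
Product: 11 2-(benzyloxy)-3,4,6-trimethoxy-5-(methoxymethoxy)benzonitrile oxide, via hydroximoyl chloride 10 (not isolated)
Conditions: NCS, DMF, rt; then Et3N, CH2Cl2, 0 °C
Reagents that add atoms: none
Why: Chlorination of the aldoxime with NCS followed by 1,3-elimination of HCl with triethylamine (the Huisgen procedure) gives the nitrile oxide; the ring has no C–H to chlorinate, and the benzyloxy and methoxy groups flanking the CNO carbon block dimerisation to the furoxan, so the dipole can be isolated by extraction and used directly.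

Step 9
Reactants: 12 2-hydroxy-6-methoxybenzaldehyde
Product: 13 2-methoxy-6-(methoxymethoxy)benzaldehyde
Conditions: MOMCl, iPr2NEt, CH2Cl2, 0 °C to rt
Reagents that add atoms: chloromethyl methyl ether (MOMCl), COCCl
Why: Standard MOM protection of the hydrogen-bonded phenol by O-alkylation, giving an acetal that survives base, heat and hydrogenation.

Step 10
Reactants: 13 2-methoxy-6-(methoxymethoxy)benzaldehyde; 14 dimethyl (1-diazo-2-oxopropyl)phosphonate
Product: 15 2-ethynyl-1-methoxy-3-(methoxymethoxy)benzene
Conditions: K2CO3, MeOH, rt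
Reagents that add atoms: dimethyl (1-diazo-2-oxopropyl)phosphonate (compound 14), CC(=O)C(=[N+]=[N-])P(=O)(OC)OC
Why: Ohira–Bestmann variant of the Seyferth–Gilbert homologation: methanolysis of the reagent gives the diazomethylphosphonate anion, whose Horner–Wadsworth–Emmons reaction with the aldehyde, loss of nitrogen and 1,2-hydride shift furnish the terminal alkyne under mild base.

Step 11
Reactants: 11 2-(benzyloxy)-3,4,6-trimethoxy-5-(methoxymethoxy)benzonitrile oxide; 15 2-ethynyl-1-methoxy-3-(methoxymethoxy)benzene
Product: 16 3-[2-(benzyloxy)-3,4,6-trimethoxy-5-(methoxymethoxy)phenyl]-5-[2-methoxy-6-(methoxymethoxy)phenyl]-1,2-oxazole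
Conditions: toluene, 80 °C (1.5 equiv of 15)
Reagents that add atoms: none
Why: Concerted, asynchronous thermal 1,3-dipolar (Huisgen) cycloaddition: the nitrile oxide carbon, the future C4, bonds to the terminal alkyne carbon, the future C3, and the nitrile oxide oxygen bonds to the internal alkyne carbon, the future C2, in one transition state. The closest known reaction type is the addition of stable di-ortho-substituted arenecarbonitrile oxides (for example mesitonitrile oxide or 2,6-dimethoxybenzonitrile oxide) to terminal arylacetylenes, which gives 3,5-diarylisoxazoles. The isoxazole ring closes by intermolecular [3+2] annulation with both ring bonds (C3–C4 and O–C2) forming together, so no cyclisation mode of an open chain is involved and no stereocentre is created. The selectivity needed is regiochemical (3,5- over 3,4-diaryl) and is secured by the terminal alkyne: its unsubstituted carbon is the less hindered terminus and carries the larger frontier-orbital coefficient for bonding to the dipole carbon, while the 3,4-isomer would place two di-ortho-substituted aryl groups on adjacent ring atoms. Furoxan formation is suppressed by the benzyloxy group on the C8a oxygen and the methoxy group on C5 that flank the dipole; the temperature is held below 100 °C to avoid isomerisation to the isocyanate, and the excess of alkyne compensates for the slow rate of a doubly hindered pair.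

Step 12
Reactants: 16 3-[2-(benzyloxy)-3,4,6-trimethoxy-5-(methoxymethoxy)phenyl]-5-[2-methoxy-6-(methoxymethoxy)phenyl]-1,2-oxazole
Product: 17 (2Z)-3-amino-3-[2-hydroxy-3,4,6-trimethoxy-5-(methoxymethoxy)phenyl]-1-[2-methoxy-6-(methoxymethoxy)phenyl]prop-2-en-1-one
Conditions: H2 (1 atm), 10% Pd/C, EtOAc–EtOH, rt
Reagents that add atoms: none
Why: Hydrogenolysis over palladium cleaves the benzyl ether and the weak N–O bond of the isoxazole, giving the hydrogen-bonded Z-enaminone (a vinylogous amide that resists further reduction) with the amino group on C4 and the ketone on C2, while MOM and methyl ethers are inert.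

Step 13
Reactants: 17 (2Z)-3-amino-3-[2-hydroxy-3,4,6-trimethoxy-5-(methoxymethoxy)phenyl]-1-[2-methoxy-6-(methoxymethoxy)phenyl]prop-2-en-1-one
Product: 19 6,2'-dihydroxy-5,7,8,6'-tetramethoxyflavone, via bis-MOM flavone 18 (not isolated)
Conditions: 80% aq. AcOH, 50 °C; then conc. HCl, MeOH, 50 °C
Reagents that add atoms: water, O
Why: Cyclodehydration of an ortho-hydroxyaryl β-enaminone to a flavone: in aqueous acetic acid the free C8a hydroxyl adds to the C2 ketone and water is lost to close the six-membered ring C while the C4 nitrogen is hydrolysed with loss of ammonia, the ring B oxygen still being blocked as its MOM ether so that only the C8a hydroxyl can close, and HCl in methanol then removes both MOM acetals by acetal exchange without affecting the aryl methyl ethers.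

**Compound list**

1 | syringaldehyde (4-hydroxy-3,5-dimethoxybenzaldehyde) | COc1cc(C=O)cc(OC)c1O | starting material
2 | 3,5-dimethoxy-4-(methoxymethoxy)benzaldehyde | COCOc1c(OC)cc(C=O)cc1OC | intermediate
3 | 2-bromo-3,5-dimethoxy-4-(methoxymethoxy)benzaldehyde | COCOc1c(OC)cc(C=O)c(Br)c1OC | intermediate
4 | 2,3,5-trimethoxy-4-(methoxymethoxy)benzaldehyde | COCOc1c(OC)cc(C=O)c(OC)c1OC | intermediate
5 | 2,3,5-trimethoxy-4-(methoxymethoxy)phenyl formate (formed in the flask in step 4) | COCOc1c(OC)cc(OC=O)c(OC)c1OC | intermediate
6 | 2,3,5-trimethoxy-4-(methoxymethoxy)phenol | COCOc1c(OC)cc(O)c(OC)c1OC | intermediate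
7 | 2-hydroxy-3,4,6-trimethoxy-5-(methoxymethoxy)benzaldehyde | COCOc1c(OC)c(C=O)c(O)c(OC)c1OC | intermediate
8 | 2-(benzyloxy)-3,4,6-trimethoxy-5-(methoxymethoxy)benzaldehyde | COCOc1c(OC)c(C=O)c(OCc2ccccc2)c(OC)c1OC | intermediate
9 | (E)-2-(benzyloxy)-3,4,6-trimethoxy-5-(methoxymethoxy)benzaldehyde oxime | COCOc1c(OC)c(/C=N/O)c(OCc2ccccc2)c(OC)c1OC | intermediate
10 | (Z)-2-(benzyloxy)-N-hydroxy-3,4,6-trimethoxy-5-(methoxymethoxy)benzenecarboximidoyl chloride (formed in the flask in step 8) | COCOc1c(OC)c(/C(Cl)=N/O)c(OCc2ccccc2)c(OC)c1OC | intermediate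
11 | 2-(benzyloxy)-3,4,6-trimethoxy-5-(methoxymethoxy)benzonitrile oxide | COCOc1c(OC)c(C#[N+][O-])c(OCc2ccccc2)c(OC)c1OC | intermediate
12 | 2-hydroxy-6-methoxybenzaldehyde | COc1cccc(O)c1C=O | starting material
13 | 2-methoxy-6-(methoxymethoxy)benzaldehyde | COCOc1cccc(OC)c1C=O | intermediate
14 | dimethyl (1-diazo-2-oxopropyl)phosphonate | CC(=O)C(=[N+]=[N-])P(=O)(OC)OC | starting material
15 | 2-ethynyl-1-methoxy-3-(methoxymethoxy)benzene | COCOc1cccc(OC)c1C#C | intermediate
16 | 3-[2-(benzyloxy)-3,4,6-trimethoxy-5-(methoxymethoxy)phenyl]-5-[2-methoxy-6-(methoxymethoxy)phenyl]-1,2-oxazole | COCOc1cccc(OC)c1-c1cc(-c2c(OCc3ccccc3)c(OC)c(OC)c(OCOC)c2OC)no1 | intermediate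
17 | (2Z)-3-amino-3-[2-hydroxy-3,4,6-trimethoxy-5-(methoxymethoxy)phenyl]-1-[2-methoxy-6-(methoxymethoxy)phenyl]prop-2-en-1-one | COCOc1cccc(OC)c1C(=O)/C=C(\N)c1c(O)c(OC)c(OC)c(OCOC)c1OC | intermediate
18 | 5,7,8-trimethoxy-2-[2-methoxy-6-(methoxymethoxy)phenyl]-6-(methoxymethoxy)-4H-chromen-4-one (formed in the flask in step 13) | COCOc1cccc(OC)c1-c1cc(=O)c2c(OC)c(OCOC)c(OC)c(OC)c2o1 | intermediate
19 | 6,2'-dihydroxy-5,7,8,6'-tetramethoxyflavone | COc1cccc(O)c1-c1cc(=O)c2c(OC)c(O)c(OC)c(OC)c2o1 | target

**Step count**

Total steps: 13. Longest linear sequence: 11 steps (steps 1–8, 11, 12, 13); the alkyne branch is steps 9–10.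

**Steps most likely to fail**

Step 11. Both partners are di-ortho-substituted, so the cycloaddition may be slower than thermal isomerisation of the dipole to the isocyanate. Fallback: the more reactive alkene replaces the alkyne. From aldehyde 13, Wittig methylenation (Ph3PCH3Br, KOtBu, THF) should give 2-ethenyl-1-methoxy-3-(methoxymethoxy)benzene F1. Cycloaddition of nitrile oxide 11 to F1 (toluene, 60 °C) should give, with the same regiochemistry, racemic 3-[2-(benzyloxy)-3,4,6-trimethoxy-5-(methoxymethoxy)phenyl]-5-[2-methoxy-6-(methoxymethoxy)phenyl]-4,5-dihydro-1,2-oxazole F2. Dehydrogenation of F2 with MnO2 (toluene, reflux) comes back to the route at isoxazole 16.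

Step 3. Reductive loss of bromine and base-induced disproportionation of the free aldehyde may compete with C–O coupling in hot methoxide. Fallback: the aldehyde is excised before the coupling. From bromide 3, Baeyer–Villiger oxidation (mCPBA, CH2Cl2; then K2CO3, MeOH) should give, through 2-bromo-3,5-dimethoxy-4-(methoxymethoxy)phenyl formate F3, the phenol 2-bromo-3,5-dimethoxy-4-(methoxymethoxy)phenol F4. Copper-catalysed methoxylation of this ortho-bromophenoxide (NaOMe, CuBr, MeOH–DMF, 100 °C, under argon), the substrate class of the bromovanillin-to-syringaldehyde conversion, comes back to the route at phenol 6, bypassing 4 and 5.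

Step 12. The hydrogenolysis of the N–O bond may stall after debenzylation, because the isoxazole is shielded by two twisted di-ortho-substituted aryl groups, or the catalyst may be deactivated by the amine formed. Fallback: the two reductions are separated. From isoxazole 16, Mo(CO)6, H2O, MeCN, 80 °C (reductive N–O cleavage by zerovalent molybdenum bound to the ring nitrogen) should give (2Z)-3-amino-3-[2-(benzyloxy)-3,4,6-trimethoxy-5-(methoxymethoxy)phenyl]-1-[2-methoxy-6-(methoxymethoxy)phenyl]prop-2-en-1-one F5. Plain hydrogenolysis of the benzyl ether of F5 (H2, 10% Pd/C, EtOAc, rt) comes back to the route at enaminone 17.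

**Further compounds**

F1 | step 11 | 2-ethenyl-1-methoxy-3-(methoxymethoxy)benzene | COCOc1cccc(OC)c1C=C
F2 | step 11 | racemic 3-[2-(benzyloxy)-3,4,6-trimethoxy-5-(methoxymethoxy)phenyl]-5-[2-methoxy-6-(methoxymethoxy)phenyl]-4,5-dihydro-1,2-oxazole | COCOc1cccc(OC)c1C1CC(c2c(OCc3ccccc3)c(OC)c(OC)c(OCOC)c2OC)=NO1
F3 | step 3 | 2-bromo-3,5-dimethoxy-4-(methoxymethoxy)phenyl formate | COCOc1c(OC)cc(OC=O)c(Br)c1OC
F4 | step 3 | 2-bromo-3,5-dimethoxy-4-(methoxymethoxy)phenol | COCOc1c(OC)cc(O)c(Br)c1OC
F5 | step 12 | (2Z)-3-amino-3-[2-(benzyloxy)-3,4,6-trimethoxy-5-(methoxymethoxy)phenyl]-1-[2-methoxy-6-(methoxymethoxy)phenyl]prop-2-en-1-one | COCOc1cccc(OC)c1C(=O)/C=C(\N)c1c(OCc2ccccc2)c(OC)c(OC)c(OCOC)c1OC
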